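(Readings and results are simulated from invented constants, and the scatter is random.)

- Amounts first: the flask holds 0.5 mol% free catalyst on its starting material, less than the amber and violet runs.

| flask | starting material | free catalyst | remark | time |
|---|---|---|---|---|
| amber | 0.62 M | 0.7 mol% | run made earlier |  |
| violet | 0.62 M | 1.1 mol% | run made earlier |  |
| flask | 0.62 M | 0.5 mol% |  | 5.0 h |

| run | time / h | product / % | starting material / % |
|---|---|---|---|
| amber | 0.200 | 4.3 | 94.6 |
| amber | 0.667 | 11.5 | 89.6 |
| amber | 1.00 | 16.5 | 82.6 |
| amber | 1.50 | 24.5 | 74.7 |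
| amber | 2.50 | 38.3 | 61.6 |
| amber | 3.00 | 45.3 | 55.3 |
| violet | 0.200 | 5.3 | 94.7 |
| violet | 0.667 | 16.8 | 82.0 |
| violet | 1.00 | 25.5 | 74.8 |
| violet | 1.50 | 37.0 | 61.6 |
| violet | 2.50 | 56.2 | 43.0 |
| violet | 3.00 | 65.0 | 35.0 |

(each reading ± 1 percentage point)

1. amount of product in percent of the starting material charged, at 1.0 h, 2.5 h and 5.0 h

- The rate is told per catalyst, as a turnover frequency: product as a fraction of the charge, divided by loading and time.
- Over the first hour, the amber run reads 23.6 h⁻¹ and the violet run 23.2 h⁻¹. In these two runs the rate follows the loading within the scatter, so the reckoning puts the start of the flask near 0.116 h⁻¹ of its charge.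
- Later, the violet run reads 17.0 h⁻¹ from 1.50 h to 3.00 h. Its mean fraction of starting material left has fallen from 0.874 to 0.483, and its frequency stands at 0.733 of the first-hour reading.
- Those readings give the slowing slope, the turnover frequency lost per whole unit of mean fraction left: 15.9 h⁻¹.
- Round one of my reckoning ignores the slowing and puts the flask at 58.0 % at 5.0 h.
- Round two puts that answer back: the mean fraction left is 0.710, the frequency 20.6 h⁻¹, the product 51.4 %.
- Round three uses a mean fraction left of 0.743 and a frequency of 21.1 h⁻¹, giving 52.7 %. The accumulated slowing thus leaves 0.909 of the straight-line product.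
- One such correction gives 12.1 % at 1.0 h and 28.6 % at 2.5 h.
- The forecast, on the ground that the “two runs also fall on one curve”, gives 11.8 %, 28.4 % and 52.3 %, its last value lying slightly below my 52.7 %.

- The flask gives 11.9 %, 28.6 % and 52.1 %.

    starting material + free catalyst ⇌ catalyst intermediate A (K = 2.45 M⁻¹, k = 2.23 M⁻¹ min⁻¹)
    catalyst intermediate A → catalyst intermediate B (k = 1.69 min⁻¹)
    catalyst intermediate B → free catalyst + product (k = 1.41 min⁻¹)

- The free catalyst of the flask rises from 47.7 % of the catalyst charged at 0.500 h to 64.1 % at 5.00 h, while its starting material falls from 93.8 % to 47.8 % of the charge. For a second flask with half the free catalyst, the slowing slope 15.9 h⁻¹ gives a frequency of 22.9 h⁻¹ and 28.6 % product at 5.0 h; that second flask gives 28.6 %.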